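All runs are calculated from invented constants, noise included.

Over 2.5 d I compare three flasks by the share of Z in Z plus X.

| flask | L | D | remark | time |
|---|---|---|---|---|
| south-east | 0.050 M | 0.70 equiv | run made earlier |  |
| north-west | 0.050 M | 1 equiv | run made earlier |  |
| eta | 0.050 M | 0.700 equiv | everything together at the start | 2.5 d |
| alpha | 0.050 M (fed, over 40 h) | 0.700 equiv | all else is in the flask from the start; the feed brings no volume worth counting | 2.5 d |
| zeta | 0.050 M | 0.700 equiv (fed, over 40 h) | all else is in the flask from the start; the feed brings no volume worth counting | 2.5 d |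

- south-east (time / d: Z / %, X / %): 0.625: 32.3, 13.9; 1.25: 22.9, 11.9; 2.08: 15.5, 12.9; 2.50: 10.5, 12.5
- north-west (time / h: Z / %, X / %): 0.833: 29.6, 18.7; 2.00: 38.1, 21.7; 4.00: 45.3, 22.9; 6.00: 45.9, 23.2

(each reading ± 1 percentage point)

- the flask with the highest share of Z in Z plus X ("all alike" if they lie within 1.5 percentage points) (eta / alpha / zeta / all alike)
- share of Z in Z plus X at the end, eta
- share of Z in Z plus X at the end, alpha
- share of Z in Z plus X at the end, zeta

- a reading or a percentage of Z counts all its forms, free or not

In the last readings of the two runs one thing looks odd. From the south-east run to the north-west run the D charge rises by a factor 1.43, yet X rises by 1.86, more than D does. In the north-west run Z plus two X reaches 92.3% of the D charged, so I let X cost two D and Z one. Then X made per Z made goes with cD. In the south-east run X is 12.5%, Z made is about 45.0%, and mean cD is about 0.0175 M. That gives 0.0630 M. This is c×, the cD at which X and Z are made equally fast; X per Z made is cD over c×, so it changes with cD. More D therefore also tips the split towards X, which clears the oddity.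

The first north-west reading gives D a lifetime on the Z route of 1.87 h. In zeta, feed rate times lifetime puts cD near 0.001638 M, so X per Z made is 0.0260. Z fades at 0.599 d⁻¹, so of Z made evenly over the feed 38.4% survives. My share for zeta is 93.7%. In alpha I expect the south-east split with that survival, 58.0%. Eta repeats the south-east run, 45.7%.

The forecast gives 46%, 54% and 88% for eta, alpha and zeta, picks zeta, and says “Zeta keeps D starved”; my zeta stands higher.

The flasks give 46.5% for eta, 55.4% for alpha and 94.2% for zeta, so zeta is highest.

    L + D → Z (k = 0.00520 L mol⁻¹ s⁻¹)
    L + 2 D → X (k = 0.104 L² mol⁻² s⁻¹)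
    G ⇌ Z, rate k3*(cs3 - [Z]) while solid is left; crystals form when [Z] > cs3 (solubility = 20.0 mM, k = 1.37 × 10⁻⁴ s⁻¹)
    Z → J (k = 6.37 × 10⁻⁶ s⁻¹)

In zeta the mean cD over the feed is 0.00132 M, far below c×, which gives X per Z made of 0.0210, and at 2.50 d zeta holds X 1.75% against Z plus J 66.5%, a ratio of 0.0264. A neighbour flask, like eta but charged with 2.80 equiv of D, has cD midway between charge and end of 0.0987 M, which over c× gives 1.57, and at 2.50 d that neighbour holds X 65.3% against Z plus J 34.7%, a ratio of 1.88.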